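**Plan**

1. The target is robinetinidol-(4α→6)-epigallocatechin. The retrosynthesis first removes ten benzyl ethers and a C8 bromine (blocking group on the lower unit), then returns C2–H/C3–OH of the upper ring C to a C2=C3 enol ether (a 4H-chromene).
2. The central cut is C2=C3 of ring C. C2 carries O1 (the phenol oxygen of ring A) and the pyrogallol ring B, so it is the carbonyl carbon of an aryl gallate in disguise, and C3 is the only carbon between C2 and the diarylmethine C4. Ester methylenation followed by ring-closing enol ether–olefin metathesis with a propenyl group on C4 closes ring C; the two helper alkene termini leave as propene.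
3. Further cuts are O1–C2 (phenol + 3,4,5-tris(benzyloxy)benzoic acid) and C4–C6 of the lower unit (anti SN2′ arylation of an allylic picolinate by the C6 arylcopper of benzylated 8-bromo-epigallocatechin).
4. Forward: the ring A allylic picolinate (4 steps) and the lower-unit aryl iodide (4 steps) are made separately and joined at C4; ring C is then closed, hydroborated, and the whole is debenzylated and debrominated.
5. Stereochemistry: the lower unit comes from (−)-epigallocatechin; C4 from a CBS reduction and 1,3-chirality transfer in the SN2′ step; C2 and C3 from hydroboration of C2=C3 anti to the C4 aryl group.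

Key step: step 13

Remark on the chemistry: electrophilic bromination of the benzylated lower unit is taken to occur at C8, as is general for benzylated flavan-3-ols, so that the subsequent iodination marks C6.

**Route**

Step 1
Reactants: 1 4-(benzyloxy)-2-hydroxybenzaldehyde
Product: 2 4-(benzyloxy)-2-[(tert-butyldimethylsilyl)oxy]benzaldehyde
Conditions: TBSCl, imidazole, DMF, rt
Reagents that add atoms: tert-butyldimethylsilyl chloride, CC(C)(C)[Si](C)(C)Cl
Why: Imidazole-promoted O-silylation of the phenol masks the future O1 with a group that survives the organometallic steps and is removed by fluoride without acid.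

Step 2
Reactants: 2 4-(benzyloxy)-2-[(tert-butyldimethylsilyl)oxy]benzaldehyde; 3 1-(triphenyl-λ5-phosphanylidene)propan-2-one
Product: 4 (E)-4-{4-(benzyloxy)-2-[(tert-butyldimethylsilyl)oxy]phenyl}but-3-en-2-one
Conditions: toluene, 90 °C
Reagents that add atoms: none
Why: Wittig olefination with a stabilised ylide under neutral conditions should give the (E)-enone; the aldehyde carbon becomes C4 and the ylide carbon C3 of the target.

Step 3
Reactants: 4 (E)-4-{4-(benzyloxy)-2-[(tert-butyldimethylsilyl)oxy]phenyl}but-3-en-2-one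
Product: 5 (R,E)-4-{4-(benzyloxy)-2-[(tert-butyldimethylsilyl)oxy]phenyl}but-3-en-2-ol
Conditions: (S)-2-methyl-CBS-oxazaborolidine (cat.), catecholborane, toluene, −78 °C; aq. NaOH work-up
Reagents that add atoms: none
Why: Corey–Bakshi–Shibata reduction: the (S)-oxazaborolidine directs 1,2-hydride delivery with the alkenyl group as the large substituent, which should give the (R)-allylic alcohol.

Step 4
Reactants: 5 (R,E)-4-{4-(benzyloxy)-2-[(tert-butyldimethylsilyl)oxy]phenyl}but-3-en-2-ol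
Product: 6 (R,E)-4-{4-(benzyloxy)-2-[(tert-butyldimethylsilyl)oxy]phenyl}but-3-en-2-yl pyridine-2-carboxylate
Conditions: pyridine-2-carboxylic acid, DCC, DMAP (cat.), CH2Cl2, 0 °C → rt
Reagents that add atoms: pyridine-2-carboxylic acid, OC(=O)c1ccccn1
Why: Steglich esterification installs, with retention at the carbinol carbon, the picolinoxy leaving group that directs the later anti SN2′ substitution.

Step 5
Reactants: 7 (−)-epigallocatechin, (2R,3R)-2-(3,4,5-trihydroxyphenyl)chromane-3,5,7-triol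
Product: 8 (2R,3R)-5,7-bis(benzyloxy)-2-[3,4,5-tris(benzyloxy)phenyl]chroman-3-ol
Conditions: BnBr, K2CO3, DMF, −10 °C → rt
Reagents that add atoms: benzyl bromide, BrCc1ccccc1
Why: Williamson etherification of the five phenols with a weak base at low temperature leaves the C3 alcohol free and should not epimerise C2.

Step 6
Reactants: 8 (2R,3R)-5,7-bis(benzyloxy)-2-[3,4,5-tris(benzyloxy)phenyl]chroman-3-ol
Product: 9 (2R,3R)-3,5,7-tris(benzyloxy)-2-[3,4,5-tris(benzyloxy)phenyl]chromane
Conditions: NaH, BnBr, Bu4NI (cat.), DMF, 0 °C → rt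
Reagents that add atoms: benzyl bromide, BrCc1ccccc1
Why: Williamson etherification of the secondary alcohol through its sodium alkoxide gives a lower unit in which every oxygen carries the same hydrogenolysable group.

Step 7
Reactants: 9 (2R,3R)-3,5,7-tris(benzyloxy)-2-[3,4,5-tris(benzyloxy)phenyl]chromane
Product: 10 (2R,3R)-3,5,7-tris(benzyloxy)-8-bromo-2-[3,4,5-tris(benzyloxy)phenyl]chromane
Conditions: N-bromosuccinimide (1 equiv), CH2Cl2, −40 → 0 °C
Reagents that add atoms: N-bromosuccinimide, O=C1CCC(=O)N1Br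
Why: Electrophilic aromatic bromination should take place at C8, the more reactive position of the phloroglucinol ring in benzylated flavan-3-ols; the bromine then blocks C8 until the last step.

Step 8
Reactants: 10 (2R,3R)-3,5,7-tris(benzyloxy)-8-bromo-2-[3,4,5-tris(benzyloxy)phenyl]chromane
Product: 11 (2R,3R)-3,5,7-tris(benzyloxy)-8-bromo-6-iodo-2-[3,4,5-tris(benzyloxy)phenyl]chromane
Conditions: N-iodosuccinimide, CF3CO2H (cat.), CH2Cl2/MeCN, 0 °C → rt
Reagents that add atoms: N-iodosuccinimide, O=C1CCC(=O)N1I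
Why: Electrophilic aromatic iodination should occur at C6, the only remaining position activated by two ortho oxygens and one para oxygen, which marks the future interflavan carbon.

Step 9
Reactants: 11 (2R,3R)-3,5,7-tris(benzyloxy)-8-bromo-6-iodo-2-[3,4,5-tris(benzyloxy)phenyl]chromane; 6 (R,E)-4-{4-(benzyloxy)-2-[(tert-butyldimethylsilyl)oxy]phenyl}but-3-en-2-yl pyridine-2-carboxylate
Product: 14 (2R,3R)-3,5,7-tris(benzyloxy)-6-[(1S,2E)-1-{4-(benzyloxy)-2-[(tert-butyldimethylsilyl)oxy]phenyl}but-2-en-1-yl]-8-bromo-2-[3,4,5-tris(benzyloxy)phenyl]chromane, via arylmagnesium chloride 12 (not isolated), via arylcopper 13 (not isolated)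
Conditions: 11, iPrMgCl·LiCl, THF, −30 °C; CuBr·SMe2, −30 °C; then 6, −30 → 0 °C
Reagents that add atoms: isopropylmagnesium chloride–lithium chloride, CC(C)[Mg]Cl.[Li]Cl (Mg and Cl of 12 only); copper bromide–dimethyl sulfide, [Cu]Br.CSC (Cu of 13 only)
Why: Iodine–magnesium exchange (iodide reacts before bromide), transmetalation to copper and anti SN2′ allylic substitution: the aryl group should attack the γ-carbon anti to the magnesium-chelated picolinoxy group, so that the (R) carbinol center is transferred into the (S) diarylmethine C4 with an (E)-propenyl group.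

Step 10
Reactants: 14 (2R,3R)-3,5,7-tris(benzyloxy)-6-[(1S,2E)-1-{4-(benzyloxy)-2-[(tert-butyldimethylsilyl)oxy]phenyl}but-2-en-1-yl]-8-bromo-2-[3,4,5-tris(benzyloxy)phenyl]chromane
Product: 15 5-(benzyloxy)-2-[(1S,2E)-1-{(2R,3R)-3,5,7-tris(benzyloxy)-8-bromo-2-[3,4,5-tris(benzyloxy)phenyl]chroman-6-yl}but-2-en-1-yl]phenol
Conditions: Bu4NF, AcOH, THF, 0 °C
Reagents that add atoms: none
Why: Fluoride-mediated desilylation of the aryl silyl ether under buffered, non-acidic conditions frees O1 without endangering the acid-labile bond between C4 and the electron-rich lower unit.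

Step 11
Reactants: 15 5-(benzyloxy)-2-[(1S,2E)-1-{(2R,3R)-3,5,7-tris(benzyloxy)-8-bromo-2-[3,4,5-tris(benzyloxy)phenyl]chroman-6-yl}but-2-en-1-yl]phenol; 16 3,4,5-tris(benzyloxy)benzoic acid
Product: 17 5-(benzyloxy)-2-[(1S,2E)-1-{(2R,3R)-3,5,7-tris(benzyloxy)-8-bromo-2-[3,4,5-tris(benzyloxy)phenyl]chroman-6-yl}but-2-en-1-yl]phenyl 3,4,5-tris(benzyloxy)benzoate
Conditions: DCC, DMAP, CH2Cl2, rt
Reagents that add atoms: none
Why: Steglich esterification places ring B on O1 as a gallate whose carbonyl carbon is the future C2.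

Step 12
Reactants: 17 5-(benzyloxy)-2-[(1S,2E)-1-{(2R,3R)-3,5,7-tris(benzyloxy)-8-bromo-2-[3,4,5-tris(benzyloxy)phenyl]chroman-6-yl}but-2-en-1-yl]phenyl 3,4,5-tris(benzyloxy)benzoate
Product: 18 (2R,3R)-3,5,7-tris(benzyloxy)-6-{(1S,2E)-1-[4-(benzyloxy)-2-({1-[3,4,5-tris(benzyloxy)phenyl]ethenyl}oxy)phenyl]but-2-en-1-yl}-8-bromo-2-[3,4,5-tris(benzyloxy)phenyl]chromane
Conditions: Cp2TiMe2, toluene/THF, 70 °C, dark
Reagents that add atoms: dimethyltitanocene Cp2TiMe2, C[Ti](C)(C1C=CC=C1)C1C=CC=C1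
Why: Petasis methylenation: thermally formed titanocene methylidene should convert the aryl ester carbonyl into the 1-arylvinyl ether under non-basic conditions that leave the propenyl group, the benzyl ethers and the aryl bromide alone.

Step 13
Reactants: 18 (2R,3R)-3,5,7-tris(benzyloxy)-6-{(1S,2E)-1-[4-(benzyloxy)-2-({1-[3,4,5-tris(benzyloxy)phenyl]ethenyl}oxy)phenyl]but-2-en-1-yl}-8-bromo-2-[3,4,5-tris(benzyloxy)phenyl]chromane
Product: 19 (4S)-7-(benzyloxy)-4-{(2R,3R)-3,5,7-tris(benzyloxy)-8-bromo-2-[3,4,5-tris(benzyloxy)phenyl]chroman-6-yl}-2-[3,4,5-tris(benzyloxy)phenyl]-4H-chromene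
Conditions: second-generation Grubbs catalyst RuCl2(=CHPh)(PCy3)(H2IMes) (cat.), 1,4-benzoquinone (cat.), toluene (high dilution), 80 °C, argon purge
Reagents that add atoms: none
Why: The ruthenium alkylidene should load onto the propenyl terminus, add [2+2] to the 1,1-disubstituted enol-ether C=CH2, and cycloreversion of the ruthenacyclobutane then forms the C2=C3 bond; this is ring-closing olefin metathesis in its enol ether–olefin variant, whose closest precedent is the conversion of methylenated esters into cyclic enol ethers such as glycals, benzofurans and 4H-chromenes. The six-membered pyran ring C is closed with the new double bond inside the ring (endocyclic C2=C3), both alkene partners being held ortho to each other on ring A and propene being expelled. No stereocenter is made: the C4 center from step 9 is only carried, and the planar C2=C3 enol ether made here is what lets step 14 set C2 and C3 from C4. The step needs ring closure to win over migration of the propenyl double bond into conjugation (which would erase C4) and over dimerisation; the ortho arrangement on ring A favours closure, 1,4-benzoquinone suppresses ruthenium hydride isomerisation and high dilution suppresses cross-metathesis. The structural basis is that C2 bears O1 of ring A and ring B, so that the enol ether is available from a simple aryl gallate.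

Step 14
Reactants: 19 (4S)-7-(benzyloxy)-4-{(2R,3R)-3,5,7-tris(benzyloxy)-8-bromo-2-[3,4,5-tris(benzyloxy)phenyl]chroman-6-yl}-2-[3,4,5-tris(benzyloxy)phenyl]-4H-chromene
Product: 21 (2R,3S,4S)-7-(benzyloxy)-4-{(2R,3R)-3,5,7-tris(benzyloxy)-8-bromo-2-[3,4,5-tris(benzyloxy)phenyl]chroman-6-yl}-2-[3,4,5-tris(benzyloxy)phenyl]chroman-3-ol, via C3-alkylborane 20 (not isolated)
Conditions: BH3·THF, THF, 0 °C → rt; then aq. NaOH, 30% H2O2, 0 °C → rt
Reagents that add atoms: borane–tetrahydrofuran, B.C1CCOC1 (boron of 20 only); hydrogen peroxide, OO (oxygen on C3)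
Why: Hydroboration–oxidation: borane should add syn to the enol ether with boron on C3 (β to O1, away from ring B) from the face opposite the C4 aryl group, and oxidation with retention then gives the 2,3-trans-3,4-trans alcohol, so that C2 and C3 are both set by C4.

Step 15
Reactants: 21 (2R,3S,4S)-7-(benzyloxy)-4-{(2R,3R)-3,5,7-tris(benzyloxy)-8-bromo-2-[3,4,5-tris(benzyloxy)phenyl]chroman-6-yl}-2-[3,4,5-tris(benzyloxy)phenyl]chroman-3-ol
Product: 22 (2R,3S,4S)-2-(3,4,5-trihydroxyphenyl)-4-[(2R,3R)-3,5,7-trihydroxy-2-(3,4,5-trihydroxyphenyl)chroman-6-yl]chromane-3,7-diol (CNP0311915.2)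
Conditions: H2 (1 atm), Pd(OH)2/C, Et3N, THF/MeOH/H2O, rt, degassed solvents
Reagents that add atoms: none
Why: Catalytic hydrogenolysis should cleave the ten benzyl ethers and, with Et3N as HBr acceptor, the C8–Br bond in one operation under neutral to weakly basic conditions that spare the interflavan bond and all five stereocenters.

**Compound list**

1 | 4-(benzyloxy)-2-hydroxybenzaldehyde | O=Cc1ccc(OCc2ccccc2)cc1O | starting material
2 | 4-(benzyloxy)-2-[(tert-butyldimethylsilyl)oxy]benzaldehyde | O=Cc1ccc(OCc2ccccc2)cc1O[Si](C)(C)C(C)(C)C | intermediate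
3 | 1-(triphenyl-λ5-phosphanylidene)propan-2-one | CC(=O)C=P(c1ccccc1)(c1ccccc1)c1ccccc1 | starting material
4 | (E)-4-{4-(benzyloxy)-2-[(tert-butyldimethylsilyl)oxy]phenyl}but-3-en-2-one | CC(=O)/C=C/c1ccc(OCc2ccccc2)cc1O[Si](C)(C)C(C)(C)C | intermediate
5 | (R,E)-4-{4-(benzyloxy)-2-[(tert-butyldimethylsilyl)oxy]phenyl}but-3-en-2-ol | C[C@@H](O)/C=C/c1ccc(OCc2ccccc2)cc1O[Si](C)(C)C(C)(C)C | intermediate
6 | (R,E)-4-{4-(benzyloxy)-2-[(tert-butyldimethylsilyl)oxy]phenyl}but-3-en-2-yl pyridine-2-carboxylate | C[C@@H](OC(=O)c1ccccn1)/C=C/c1ccc(OCc2ccccc2)cc1O[Si](C)(C)C(C)(C)C | intermediate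
7 | (−)-epigallocatechin, (2R,3R)-2-(3,4,5-trihydroxyphenyl)chromane-3,5,7-triol | c1c(O)cc2c(c1O)C[C@@H](O)[C@@H](c3cc(O)c(O)c(O)c3)O2 | starting material
8 | (2R,3R)-5,7-bis(benzyloxy)-2-[3,4,5-tris(benzyloxy)phenyl]chroman-3-ol | c1c(OCc4ccccc4)cc2c(c1OCc4ccccc4)C[C@@H](O)[C@@H](c3cc(OCc4ccccc4)c(OCc4ccccc4)c(OCc4ccccc4)c3)O2 | intermediate
9 | (2R,3R)-3,5,7-tris(benzyloxy)-2-[3,4,5-tris(benzyloxy)phenyl]chromane | c1c(OCc4ccccc4)cc2c(c1OCc4ccccc4)C[C@@H](OCc4ccccc4)[C@@H](c3cc(OCc4ccccc4)c(OCc4ccccc4)c(OCc4ccccc4)c3)O2 | intermediate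
10 | (2R,3R)-3,5,7-tris(benzyloxy)-8-bromo-2-[3,4,5-tris(benzyloxy)phenyl]chromane | c1c(OCc4ccccc4)c(Br)c2c(c1OCc4ccccc4)C[C@@H](OCc4ccccc4)[C@@H](c3cc(OCc4ccccc4)c(OCc4ccccc4)c(OCc4ccccc4)c3)O2 | intermediate
11 | (2R,3R)-3,5,7-tris(benzyloxy)-8-bromo-6-iodo-2-[3,4,5-tris(benzyloxy)phenyl]chromane | Ic1c(OCc4ccccc4)c(Br)c2c(c1OCc4ccccc4)C[C@@H](OCc4ccccc4)[C@@H](c3cc(OCc4ccccc4)c(OCc4ccccc4)c(OCc4ccccc4)c3)O2 | intermediate
12 | arylmagnesium chloride: 6-(chloromagnesio) derivative of 10 | Cl[Mg]c1c(OCc4ccccc4)c(Br)c2c(c1OCc4ccccc4)C[C@@H](OCc4ccccc4)[C@@H](c3cc(OCc4ccccc4)c(OCc4ccccc4)c(OCc4ccccc4)c3)O2 | intermediate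
13 | arylcopper: 6-cuprio derivative of 10 (ArCu·MgBrCl) | [Cu]c1c(OCc4ccccc4)c(Br)c2c(c1OCc4ccccc4)C[C@@H](OCc4ccccc4)[C@@H](c3cc(OCc4ccccc4)c(OCc4ccccc4)c(OCc4ccccc4)c3)O2 | intermediate
14 | (2R,3R)-3,5,7-tris(benzyloxy)-6-[(1S,2E)-1-{4-(benzyloxy)-2-[(tert-butyldimethylsilyl)oxy]phenyl}but-2-en-1-yl]-8-bromo-2-[3,4,5-tris(benzyloxy)phenyl]chromane | C/C=C/[C@@H](c1ccc(OCc2ccccc2)cc1O[Si](C)(C)C(C)(C)C)c1c(OCc4ccccc4)c(Br)c2c(c1OCc4ccccc4)C[C@@H](OCc4ccccc4)[C@@H](c3cc(OCc4ccccc4)c(OCc4ccccc4)c(OCc4ccccc4)c3)O2 | intermediate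
15 | 5-(benzyloxy)-2-[(1S,2E)-1-{(2R,3R)-3,5,7-tris(benzyloxy)-8-bromo-2-[3,4,5-tris(benzyloxy)phenyl]chroman-6-yl}but-2-en-1-yl]phenol | C/C=C/[C@@H](c1ccc(OCc2ccccc2)cc1O)c1c(OCc4ccccc4)c(Br)c2c(c1OCc4ccccc4)C[C@@H](OCc4ccccc4)[C@@H](c3cc(OCc4ccccc4)c(OCc4ccccc4)c(OCc4ccccc4)c3)O2 | intermediate
16 | 3,4,5-tris(benzyloxy)benzoic acid | OC(=O)c1cc(OCc2ccccc2)c(OCc2ccccc2)c(OCc2ccccc2)c1 | starting material
17 | 5-(benzyloxy)-2-[(1S,2E)-1-{(2R,3R)-3,5,7-tris(benzyloxy)-8-bromo-2-[3,4,5-tris(benzyloxy)phenyl]chroman-6-yl}but-2-en-1-yl]phenyl 3,4,5-tris(benzyloxy)benzoate | C/C=C/[C@@H](c1ccc(OCc2ccccc2)cc1OC(=O)c1cc(OCc2ccccc2)c(OCc2ccccc2)c(OCc2ccccc2)c1)c1c(OCc4ccccc4)c(Br)c2c(c1OCc4ccccc4)C[C@@H](OCc4ccccc4)[C@@H](c3cc(OCc4ccccc4)c(OCc4ccccc4)c(OCc4ccccc4)c3)O2 | intermediate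
18 | (2R,3R)-3,5,7-tris(benzyloxy)-6-{(1S,2E)-1-[4-(benzyloxy)-2-({1-[3,4,5-tris(benzyloxy)phenyl]ethenyl}oxy)phenyl]but-2-en-1-yl}-8-bromo-2-[3,4,5-tris(benzyloxy)phenyl]chromane | C/C=C/[C@@H](c1ccc(OCc2ccccc2)cc1OC(=C)c1cc(OCc2ccccc2)c(OCc2ccccc2)c(OCc2ccccc2)c1)c1c(OCc4ccccc4)c(Br)c2c(c1OCc4ccccc4)C[C@@H](OCc4ccccc4)[C@@H](c3cc(OCc4ccccc4)c(OCc4ccccc4)c(OCc4ccccc4)c3)O2 | intermediate
19 | (4S)-7-(benzyloxy)-4-{(2R,3R)-3,5,7-tris(benzyloxy)-8-bromo-2-[3,4,5-tris(benzyloxy)phenyl]chroman-6-yl}-2-[3,4,5-tris(benzyloxy)phenyl]-4H-chromene | O(Cc5ccccc5)c1ccc2c(c1)OC(c1cc(OCc3ccccc3)c(OCc3ccccc3)c(OCc3ccccc3)c1)=C[C@@H]2c1c(OCc4ccccc4)c(Br)c2c(c1OCc4ccccc4)C[C@@H](OCc4ccccc4)[C@@H](c3cc(OCc4ccccc4)c(OCc4ccccc4)c(OCc4ccccc4)c3)O2 | intermediate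
20 | C3-alkylborane from 19: BH2 on C3 trans to the C4 aryl group, C2–H cis to boron, ring B trans to boron | O(Cc5ccccc5)c1ccc2c(c1)O[C@H](c1cc(OCc3ccccc3)c(OCc3ccccc3)c(OCc3ccccc3)c1)[C@@H](B)[C@@H]2c1c(OCc4ccccc4)c(Br)c2c(c1OCc4ccccc4)C[C@@H](OCc4ccccc4)[C@@H](c3cc(OCc4ccccc4)c(OCc4ccccc4)c(OCc4ccccc4)c3)O2 | intermediate
21 | (2R,3S,4S)-7-(benzyloxy)-4-{(2R,3R)-3,5,7-tris(benzyloxy)-8-bromo-2-[3,4,5-tris(benzyloxy)phenyl]chroman-6-yl}-2-[3,4,5-tris(benzyloxy)phenyl]chroman-3-ol | O(Cc5ccccc5)c1ccc2c(c1)O[C@H](c1cc(OCc3ccccc3)c(OCc3ccccc3)c(OCc3ccccc3)c1)[C@@H](O)[C@@H]2c1c(OCc4ccccc4)c(Br)c2c(c1OCc4ccccc4)C[C@@H](OCc4ccccc4)[C@@H](c3cc(OCc4ccccc4)c(OCc4ccccc4)c(OCc4ccccc4)c3)O2 | intermediate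
22 | (2R,3S,4S)-2-(3,4,5-trihydroxyphenyl)-4-[(2R,3R)-3,5,7-trihydroxy-2-(3,4,5-trihydroxyphenyl)chroman-6-yl]chromane-3,7-diol, robinetinidol-(4α→6)-epigallocatechin | Oc1ccc2c(c1)O[C@H](c1cc(O)c(O)c(O)c1)[C@@H](O)[C@@H]2c1c(O)cc2c(c1O)C[C@@H](O)[C@@H](c1cc(O)c(O)c(O)c1)O2 | target

**Step count and risks**

Total step count: 15. Longest linear sequence: 11 steps (7 → 22 through steps 5–15; equally 1 → 22 through steps 1–4 and 9–15).

Steps most likely to fail:

Step 9. The hindered 2,6-dialkoxyaryl group may transfer sluggishly to the γ-carbon, attack may occur at the α-carbon instead, or chirality transfer may be incomplete if the electron-rich picolinate ionises. The fallback sets out from 11 (with aldehyde 2) and comes back at 14. The arylmagnesium chloride 12 made from 11 is added to aldehyde 2 in THF at −40 °C, a carbonyl addition that tolerates the hindrance, to give the diarylmethanol F1 as a mixture of carbinol epimers. BF3·OEt2 in CH2Cl2 at −78 °C then ionises F1 to the doubly donor-stabilised diarylmethyl cation, which is trapped at carbon by potassium (E)-prop-1-enyltrifluoroborate, K[CH3CH=CHBF3], by ipso substitution with retention of alkene geometry. This should give 14 together with its C4 epimer; because the lower unit is homochiral the two are diastereomers and should be separable by chromatography, at the cost of stereocontrol at C4.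

Step 13. Initiation at two hindered alkenes may be slow, and ruthenium hydride species may move the propenyl double bond (or the product double bond) into conjugation, which destroys the C4 stereocenter. The fallback sets out from ester 17 and comes back at 19. A one-flask olefinic-ester cyclisation with the Takai–Utimoto titanium ethylidene reagent (TiCl4, TMEDA, Zn, PbCl2 cat., CH3CHBr2, THF/CH2Cl2, 65 °C) joins the ester carbonyl carbon and the propenyl CH directly by carbonyl olefination at titanium, with no metal hydride and no separate enol ether. Compounds outside the list made on this way: none F0.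

Step 14. Borane may add from the face of the C4 aryl group or place boron on C2, and the C3 borane may undergo β-elimination of the aryloxy group with opening of ring C. The fallback sets out from 19 and comes back at 21. Dimethyldioxirane (acetone/CH2Cl2, −78 °C) should epoxidise the enol ether from the face opposite the C4 aryl group to give the 2,3-epoxide F2. i-Bu2AlH in CH2Cl2 at −78 °C then coordinates the oxirane oxygen, the C2–O bond opens to the ring B-stabilised oxocarbenium ion and hydride is delivered to C2 from the same face, which should give 21 with the same 2,3-trans-3,4-trans arrangement.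

**Further compounds**

F1 | step 9 | {4-(benzyloxy)-2-[(tert-butyldimethylsilyl)oxy]phenyl}{(2R,3R)-3,5,7-tris(benzyloxy)-8-bromo-2-[3,4,5-tris(benzyloxy)phenyl]chroman-6-yl}methanol (both carbinol epimers) | OC(c1ccc(OCc2ccccc2)cc1O[Si](C)(C)C(C)(C)C)c1c(OCc4ccccc4)c(Br)c2c(c1OCc4ccccc4)C[C@@H](OCc4ccccc4)[C@@H](c3cc(OCc4ccccc4)c(OCc4ccccc4)c(OCc4ccccc4)c3)O2
F0 | step 13 | none | none
F2 | step 14 | 2,3-epoxide of 19 (oxirane oxygen on C2 and C3, on the face opposite the C4 aryl group) | O(Cc5ccccc5)c1ccc2c(c1)O[C@]3(c1cc(OCc6ccccc6)c(OCc6ccccc6)c(OCc6ccccc6)c1)[C@@H](O3)[C@@H]2c1c(OCc4ccccc4)c(Br)c2c(c1OCc4ccccc4)C[C@@H](OCc4ccccc4)[C@@H](c3cc(OCc4ccccc4)c(OCc4ccccc4)c(OCc4ccccc4)c3)O2
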